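Assumption: the target has no stereocentre and no stereogenic double bond, so it is achiral and no stereocontrol is needed; the route gives the one defined constitution.

## Retrosynthetic overview

1. Target 23 ⇐ global hydrogenolysis of the tribenzyl-protected tridepside 22.
2. 22 ⇐ two aryl-ester (depside) disconnections: A-ring acid 16, B-ring allyl orsellinate 9 and C-ring benzyl orsellinate 8, assembled A→B→C.
3. 8 and 9 ⇐ orsellinic acid 7 ⇐ ethyl orsellinate 6. Acid 16 ⇐ 6 by 4-O-benzylation, ortho-formylation at C3, Dakin oxidation, O-methylation and saponification.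
4. 6 ⇐ ethyl acetoacetate 1 + ethyl crotonate 2: intermolecular Michael addition (key C–C bond), Dieckmann closure, bromination/aromatisation, debromination.
5. Ring order: one carbocycle-forming sequence only (Michael–Dieckmann cyclohexanedione → arene), run once in bulk and divided to supply rings A, B and C.

## Route

Step 1
Reactants: 1 ethyl acetoacetate; 2 ethyl (E)-but-2-enoate (ethyl crotonate)
Product: 4 ethyl 6-methyl-2,4-dioxocyclohexane-1-carboxylate (ethyl dihydroorsellinate), via Michael adduct 3 (not isolated)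
Conditions: NaOEt (1.05 equiv), EtOH, reflux, 3 h; then aq HCl, 0 °C
Reagents that add atoms: none
Why: Intermolecular Michael addition of the acetoacetate enolate to the crotonate gives 3, which closes by Dieckmann (intramolecular Claisen) condensation, driven by the stabilised dione enolate; the two sp3 centres of 4 are racemic and are erased in step 2.

Step 2
Reactants: 4 ethyl 6-methyl-2,4-dioxocyclohexane-1-carboxylate
Product: 5 ethyl 3,5-dibromo-2,4-dihydroxy-6-methylbenzoate
Conditions: Br2 (3.05 equiv), AcOH, 10 °C → rt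
Reagents that add atoms: bromine, BrBr
Why: Enol bromination and dehydrobromination aromatise the 1,3-dione (oxidative aromatisation), and the resulting resorcinol takes up bromine at both free ring positions by electrophilic aromatic substitution, giving one crystalline product.

Step 3
Reactants: 5 ethyl 3,5-dibromo-2,4-dihydroxy-6-methylbenzoate
Product: 6 ethyl 2,4-dihydroxy-6-methylbenzoate (ethyl orsellinate)
Conditions: H2 (1 atm), 10% Pd/C, NaOAc (2.5 equiv), EtOH, rt
Reagents that add atoms: none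
Why: Catalytic hydrogenolysis of both aryl C–Br bonds (hydrodehalogenation) is clean because the hindered ester and the phenols are inert to H2/Pd.

Step 4
Reactants: 6 ethyl 2,4-dihydroxy-6-methylbenzoate
Product: 7 2,4-dihydroxy-6-methylbenzoic acid (orsellinic acid)
Conditions: 10% aq NaOH, 60 °C, N2; then cold 2 M HCl to pH 2, 0 °C
Reagents that add atoms: sodium hydroxide, [Na+].[OH-]
Why: Saponification (BAc2) of the ester; the acid is liberated cold because orsellinic acid decarboxylates on heating in acid.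

Step 5
Reactants: 7 2,4-dihydroxy-6-methylbenzoic acid
Product: 8 benzyl 2,4-dihydroxy-6-methylbenzoate (benzyl orsellinate)
Conditions: BnBr (1.05 equiv), KHCO3 (1.2 equiv), DMF, rt
Reagents that add atoms: benzyl bromide, BrCc1ccccc1
Why: Bicarbonate ionises only the carboxylic acid, so SN2 O-alkylation of the carboxylate leaves both phenols free.

Step 6
Reactants: 7 2,4-dihydroxy-6-methylbenzoic acid
Product: 9 prop-2-en-1-yl 2,4-dihydroxy-6-methylbenzoate (allyl orsellinate)
Conditions: allyl bromide (1.05 equiv), KHCO3 (1.2 equiv), DMF, rt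
Reagents that add atoms: allyl bromide, C=CCBr
Why: The same chemoselective carboxylate SN2 alkylation installs an ester that can later be removed without touching benzyl groups or depside bonds.

Step 7
Reactants: 6 ethyl 2,4-dihydroxy-6-methylbenzoate
Product: 10 ethyl 4-(benzyloxy)-2-hydroxy-6-methylbenzoate
Conditions: BnBr (1.05 equiv), K2CO3 (1.1 equiv), acetone, reflux
Reagents that add atoms: benzyl bromide, BrCc1ccccc1
Why: Williamson etherification is selective for the 4-OH because the 2-OH is hydrogen-bonded to the ester carbonyl and much less nucleophilic.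

Step 8
Reactants: 10 ethyl 4-(benzyloxy)-2-hydroxy-6-methylbenzoate
Product: 12 ethyl 4-(benzyloxy)-3-formyl-2-hydroxy-6-methylbenzoate, via hydroxymethyl phenol 11 (not isolated)
Conditions: MgCl2 (2 equiv), Et3N (4 equiv), (CH2O)n (6 equiv), MeCN, reflux; then 1 M HCl
Reagents that add atoms: paraformaldehyde (formaldehyde), C=O
Why: Magnesium-phenoxide-directed ortho-formylation (Casnati–Skattebøl) delivers formaldehyde only ortho to the free OH, and C3 is the sole free ortho position; alcohol 11 is oxidised in situ by hydride transfer to a second formaldehyde.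

Step 9
Reactants: 12 ethyl 4-(benzyloxy)-3-formyl-2-hydroxy-6-methylbenzoate
Product: 14 ethyl 4-(benzyloxy)-2,3-dihydroxy-6-methylbenzoate, via aryl formate 13 (not isolated)
Conditions: 30% H2O2 (1.3 equiv), 1 M aq NaOH (1.1 equiv), THF, 0 °C → rt, N2; then dilute HCl
Reagents that add atoms: hydrogen peroxide, OO
Why: Dakin oxidation of the ortho-hydroxybenzaldehyde (hydroperoxide addition, aryl migration, formate hydrolysis) replaces CHO by OH; the hindered ethyl ester and the benzyl ether are inert.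

Step 10
Reactants: 14 ethyl 4-(benzyloxy)-2,3-dihydroxy-6-methylbenzoate
Product: 15 ethyl 4-(benzyloxy)-2,3-dimethoxy-6-methylbenzoate
Conditions: MeI (3 equiv), K2CO3 (3 equiv), DMF, 55 °C
Reagents that add atoms: iodomethane, CI
Why: Exhaustive Williamson methylation in DMF alkylates both the free 3-OH and the chelated 2-OH.

Step 11
Reactants: 15 ethyl 4-(benzyloxy)-2,3-dimethoxy-6-methylbenzoate
Product: 16 4-(benzyloxy)-2,3-dimethoxy-6-methylbenzoic acid
Conditions: KOH (5 equiv), DMSO/H2O 4:1, 90 °C; then 2 M HCl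
Reagents that add atoms: potassium hydroxide, [K+].[OH-]
Why: Poorly solvated hydroxide in aqueous DMSO saponifies the di-ortho-substituted benzoate, and the acid cannot decarboxylate easily because it has no free ortho/para OH.

Step 12
Reactants: 16 4-(benzyloxy)-2,3-dimethoxy-6-methylbenzoic acid; 9 prop-2-en-1-yl 2,4-dihydroxy-6-methylbenzoate
Product: 18 prop-2-en-1-yl 4-{[4-(benzyloxy)-2,3-dimethoxy-6-methylbenzoyl]oxy}-2-hydroxy-6-methylbenzoate, via mixed anhydride 17 (not isolated)
Conditions: TFAA (4 equiv), dry toluene, rt, 4–16 h; aq NaHCO3 work-up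
Reagents that add atoms: trifluoroacetic anhydride, O=C(OC(=O)C(F)(F)F)C(F)(F)F (its CF3CO group is present in 17 only)
Why: Mixed-anhydride depside esterification; the electron-rich hindered acid is activated as its trifluoroacetyl anhydride and acylates the free 4-OH of 9, while the chelated 2-OH does not react.

Step 13
Reactants: 18 prop-2-en-1-yl 4-{[4-(benzyloxy)-2,3-dimethoxy-6-methylbenzoyl]oxy}-2-hydroxy-6-methylbenzoate
Product: 19 prop-2-en-1-yl 2-(benzyloxy)-4-{[4-(benzyloxy)-2,3-dimethoxy-6-methylbenzoyl]oxy}-6-methylbenzoate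
Conditions: BnBr (1.5 equiv), K2CO3 (2 equiv), dry DMF, 50 °C
Reagents that add atoms: benzyl bromide, BrCc1ccccc1
Why: Williamson benzylation of the only remaining phenol; the depside ester is a di-ortho-substituted benzoate and resists anhydrous carbonate, and the acyl group is meta to the phenoxide so it cannot migrate.

Step 14
Reactants: 19 prop-2-en-1-yl 2-(benzyloxy)-4-{[4-(benzyloxy)-2,3-dimethoxy-6-methylbenzoyl]oxy}-6-methylbenzoate
Product: 20 2-(benzyloxy)-4-{[4-(benzyloxy)-2,3-dimethoxy-6-methylbenzoyl]oxy}-6-methylbenzoic acid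
Conditions: Pd(PPh3)4 (5 mol %), morpholine (3 equiv), THF, rt; then dilute HCl
Reagents that add atoms: none
Why: Tsuji–Trost deallylation via a π-allyl-palladium complex trapped by morpholine frees the acid under neutral conditions that spare benzyl ethers and the hindered aryl ester.

Step 15
Reactants: 20 2-(benzyloxy)-4-{[4-(benzyloxy)-2,3-dimethoxy-6-methylbenzoyl]oxy}-6-methylbenzoic acid; 8 benzyl 2,4-dihydroxy-6-methylbenzoate
Product: 22 benzyl 4-{[2-(benzyloxy)-4-{[4-(benzyloxy)-2,3-dimethoxy-6-methylbenzoyl]oxy}-6-methylbenzoyl]oxy}-2-hydroxy-6-methylbenzoate, via mixed anhydride 21 (not isolated)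
Conditions: TFAA (4 equiv), dry toluene, rt, 16 h; aq NaHCO3 work-up
Reagents that add atoms: trifluoroacetic anhydride, O=C(OC(=O)C(F)(F)F)C(F)(F)F (its CF3CO group is present in 21 only)
Why: A second mixed-anhydride depside esterification; acid 20 has no free OH and cannot self-condense, and 8 reacts only at its non-chelated 4-OH.

Step 16
Reactants: 22 benzyl 4-{[2-(benzyloxy)-4-{[4-(benzyloxy)-2,3-dimethoxy-6-methylbenzoyl]oxy}-6-methylbenzoyl]oxy}-2-hydroxy-6-methylbenzoate
Product: 23 4-{[2-hydroxy-4-{[4-hydroxy-2,3-dimethoxy-6-methylbenzoyl]oxy}-6-methylbenzoyl]oxy}-2-hydroxy-6-methylbenzoic acid (target)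
Conditions: H2 (1 atm), 10% Pd/C, EtOAc, rt
Reagents that add atoms: none
Why: Neutral catalytic hydrogenolysis removes the two benzyl ethers and the benzyl ester in one operation; aryl esters and methyl ethers are inert, so both depside bonds survive.

## Compound list

1 | ethyl acetoacetate | CCOC(=O)CC(C)=O | starting material
2 | ethyl (E)-but-2-enoate (ethyl crotonate) | C/C=C/C(=O)OCC | starting material
3 | diethyl 2-acetyl-3-methylpentanedioate (Michael adduct, racemic diastereomer mixture) | CCOC(=O)CC(C)C(C(C)=O)C(=O)OCC | intermediate (not isolated)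
4 | ethyl 6-methyl-2,4-dioxocyclohexane-1-carboxylate (racemic, enolised; stereocentres erased in step 2) | CCOC(=O)C1C(C)CC(=O)CC1=O | intermediate
5 | ethyl 3,5-dibromo-2,4-dihydroxy-6-methylbenzoate | CCOC(=O)c1c(C)c(Br)c(O)c(Br)c1O | intermediate
6 | ethyl 2,4-dihydroxy-6-methylbenzoate (ethyl orsellinate) | CCOC(=O)c1c(C)cc(O)cc1O | intermediate
7 | 2,4-dihydroxy-6-methylbenzoic acid (orsellinic acid) | Cc1cc(O)cc(O)c1C(=O)O | intermediate
8 | benzyl 2,4-dihydroxy-6-methylbenzoate | Cc1cc(O)cc(O)c1C(=O)OCc1ccccc1 | intermediate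
9 | prop-2-en-1-yl 2,4-dihydroxy-6-methylbenzoate | Cc1cc(O)cc(O)c1C(=O)OCC=C | intermediate
10 | ethyl 4-(benzyloxy)-2-hydroxy-6-methylbenzoate | CCOC(=O)c1c(C)cc(OCc2ccccc2)cc1O | intermediate
11 | ethyl 4-(benzyloxy)-2-hydroxy-3-(hydroxymethyl)-6-methylbenzoate | CCOC(=O)c1c(C)cc(OCc2ccccc2)c(CO)c1O | intermediate (not isolated)
12 | ethyl 4-(benzyloxy)-3-formyl-2-hydroxy-6-methylbenzoate | CCOC(=O)c1c(C)cc(OCc2ccccc2)c(C=O)c1O | intermediate
13 | ethyl 4-(benzyloxy)-3-(formyloxy)-2-hydroxy-6-methylbenzoate | CCOC(=O)c1c(C)cc(OCc2ccccc2)c(OC=O)c1O | intermediate (not isolated)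
14 | ethyl 4-(benzyloxy)-2,3-dihydroxy-6-methylbenzoate | CCOC(=O)c1c(C)cc(OCc2ccccc2)c(O)c1O | intermediate
15 | ethyl 4-(benzyloxy)-2,3-dimethoxy-6-methylbenzoate | CCOC(=O)c1c(C)cc(OCc2ccccc2)c(OC)c1OC | intermediate
16 | 4-(benzyloxy)-2,3-dimethoxy-6-methylbenzoic acid | OC(=O)c1c(C)cc(OCc2ccccc2)c(OC)c1OC | intermediate
17 | 4-(benzyloxy)-2,3-dimethoxy-6-methylbenzoic trifluoroacetic anhydride | O=C(OC(=O)C(F)(F)F)c1c(C)cc(OCc2ccccc2)c(OC)c1OC | intermediate (not isolated)
18 | prop-2-en-1-yl 4-{[4-(benzyloxy)-2,3-dimethoxy-6-methylbenzoyl]oxy}-2-hydroxy-6-methylbenzoate | C=CCOC(=O)c1c(C)cc(OC(=O)c2c(C)cc(OCc3ccccc3)c(OC)c2OC)cc1O | intermediate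
19 | prop-2-en-1-yl 2-(benzyloxy)-4-{[4-(benzyloxy)-2,3-dimethoxy-6-methylbenzoyl]oxy}-6-methylbenzoate | C=CCOC(=O)c1c(C)cc(OC(=O)c2c(C)cc(OCc3ccccc3)c(OC)c2OC)cc1OCc1ccccc1 | intermediate
20 | 2-(benzyloxy)-4-{[4-(benzyloxy)-2,3-dimethoxy-6-methylbenzoyl]oxy}-6-methylbenzoic acid | OC(=O)c1c(C)cc(OC(=O)c2c(C)cc(OCc3ccccc3)c(OC)c2OC)cc1OCc1ccccc1 | intermediate
21 | 2-(benzyloxy)-4-{[4-(benzyloxy)-2,3-dimethoxy-6-methylbenzoyl]oxy}-6-methylbenzoic trifluoroacetic anhydride | O=C(OC(=O)C(F)(F)F)c1c(C)cc(OC(=O)c2c(C)cc(OCc3ccccc3)c(OC)c2OC)cc1OCc1ccccc1 | intermediate (not isolated)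
22 | benzyl 4-{[2-(benzyloxy)-4-{[4-(benzyloxy)-2,3-dimethoxy-6-methylbenzoyl]oxy}-6-methylbenzoyl]oxy}-2-hydroxy-6-methylbenzoate | O=C(OCc1ccccc1)c1c(C)cc(OC(=O)c2c(C)cc(OC(=O)c3c(C)cc(OCc4ccccc4)c(OC)c3OC)cc2OCc2ccccc2)cc1O | intermediate
23 | 4-{[2-hydroxy-4-{[4-hydroxy-2,3-dimethoxy-6-methylbenzoyl]oxy}-6-methylbenzoyl]oxy}-2-hydroxy-6-methylbenzoic acid (CNP0319613.0, achiral) | COc1c(O)cc(C)c(C(=O)Oc2cc(C)c(C(=O)Oc3cc(C)c(C(=O)O)c(O)c3)c(O)c2)c1OC | target

## Summary

Total step count: 16.
Longest linear sequence: 13 steps (1, 2, 3, 7, 8, 9, 10, 11, 12, 13, 14, 15, 16).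

Three steps most likely to fail:

Step 8 (ortho-formylation of a chelated, flanked salicylate; it may be sluggish). The fallback sets out from 2 and comes back at 15, bypassing steps 8–10 by building the C3 oxygen in from the start. Ethyl 4-methoxy-3-oxobutanoate is added to 2 (NaOEt, EtOH, reflux) to give, via diethyl 2-(2-methoxyacetyl)-3-methylpentanedioate F1 (not isolated), ethyl 3-methoxy-6-methyl-2,4-dioxocyclohexane-1-carboxylate F2. Aerobic Pd-catalysed dehydrogenation (Pd(TFA)2, 2-(dimethylamino)pyridine, TsOH, O2, DMSO, 80 °C) gives ethyl 2,4-dihydroxy-3-methoxy-6-methylbenzoate F3. Selective benzylation of the non-chelated 4-OH (BnBr, K2CO3, acetone) gives ethyl 4-(benzyloxy)-2-hydroxy-3-methoxy-6-methylbenzoate F4, and methylation of the 2-OH (MeI, K2CO3, DMF) gives 15.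

Step 9 (Dakin oxidation; the catechol product may over-oxidise in alkaline peroxide). The fallback sets out from 12 and comes back at 15, so that no free catechol is ever exposed to oxidant. The 2-OH of 12 is methylated first (MeI, K2CO3, DMF) to give ethyl 4-(benzyloxy)-3-formyl-2-methoxy-6-methylbenzoate F5. Baeyer–Villiger oxidation (mCPBA, CH2Cl2) gives ethyl 4-(benzyloxy)-3-(formyloxy)-2-methoxy-6-methylbenzoate F6. Methanolysis (cat. K2CO3, MeOH) gives ethyl 4-(benzyloxy)-3-hydroxy-2-methoxy-6-methylbenzoate F7, and methylation (MeI, K2CO3, DMF) gives 15.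

Step 15 (acid-mediated coupling of the bulky didepside acid; low conversion or acyl scrambling is possible). The fallback sets out from 20 and comes back at 22, replacing the in-situ mixed anhydride by an isolated acyl chloride used under basic conditions. Acid 20 with oxalyl chloride and cat. DMF in CH2Cl2 gives 2-(benzyloxy)-4-{[4-(benzyloxy)-2,3-dimethoxy-6-methylbenzoyl]oxy}-6-methylbenzoyl chloride F8. This is added to 8 with Et3N and cat. DMAP in CH2Cl2 at 0 °C, acylating the non-chelated 4-OH to give 22.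

## Further compounds

F1 | step 8 | diethyl 2-(2-methoxyacetyl)-3-methylpentanedioate | CCOC(=O)CC(C)C(C(=O)COC)C(=O)OCC
F2 | step 8 | ethyl 3-methoxy-6-methyl-2,4-dioxocyclohexane-1-carboxylate | CCOC(=O)C1C(C)CC(=O)C(OC)C1=O
F3 | step 8 | ethyl 2,4-dihydroxy-3-methoxy-6-methylbenzoate | CCOC(=O)c1c(C)cc(O)c(OC)c1O
F4 | step 8 | ethyl 4-(benzyloxy)-2-hydroxy-3-methoxy-6-methylbenzoate | CCOC(=O)c1c(C)cc(OCc2ccccc2)c(OC)c1O
F5 | step 9 | ethyl 4-(benzyloxy)-3-formyl-2-methoxy-6-methylbenzoate | CCOC(=O)c1c(C)cc(OCc2ccccc2)c(C=O)c1OC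
F6 | step 9 | ethyl 4-(benzyloxy)-3-(formyloxy)-2-methoxy-6-methylbenzoate | CCOC(=O)c1c(C)cc(OCc2ccccc2)c(OC=O)c1OC
F7 | step 9 | ethyl 4-(benzyloxy)-3-hydroxy-2-methoxy-6-methylbenzoate | CCOC(=O)c1c(C)cc(OCc2ccccc2)c(O)c1OC
F8 | step 15 | 2-(benzyloxy)-4-{[4-(benzyloxy)-2,3-dimethoxy-6-methylbenzoyl]oxy}-6-methylbenzoyl chloride | O=C(Cl)c1c(C)cc(OC(=O)c2c(C)cc(OCc3ccccc3)c(OC)c2OC)cc1OCc1ccccc1
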